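**Retrosynthetic overview**

1. Both aryl ketones are cut last: the two 2,4-dihydroxyphenyl rings (rings C and D) come from a twofold C-acylation of resorcinol by a diaryl ether dipropanoic acid.
2. The strategy rests on ring A, the hydroxylated ether ring (propanoyl chain on C1, aryloxy on C3, hydroxyl on C4). It maps onto a 3-aryloxy-4H-pyran-4-one: the pyranone C3–O is the ether oxygen, C4=O becomes the phenol, and the ring oxygen is exchanged for the chain-bearing C1 through a silyloxypyrylium/phosphorus ylide sequence (new bonds C1–C6 and C1=C2).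
3. The aryloxypyranone is assembled on the phenol oxygen of methyl dihydroferulate (ring B) by O-alkylation with chloroacetone, two formyl equivalents and acid closure. This avoids O-arylating 3-hydroxy-4H-pyran-4-one with an aryl aldehyde, which would compete with aldol-type attack at its C2.
4. Ring order: ring B (bought), then the pyranone, then ring A (step 3), then rings C and D (bought resorcinol) are attached.

Key step: step 3

Assumption: ylide addition to pyrylium 9 is drawn at C6; addition at C2 gives the regioisomeric 2H-pyran and open chain, which should close to the same arene 12.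

**Route**

Step 1
Reactants: 1 methyl 3-(4-hydroxy-3-methoxyphenyl)propanoate; 2 chloroacetone (1-chloropropan-2-one)
Product: 3 methyl 3-[3-methoxy-4-(2-oxopropoxy)phenyl]propanoate
Conditions: K2CO3, KI (cat.), acetone, reflux
Reagents that add atoms: chloroacetone, CC(=O)CCl
Why: Williamson ether synthesis, in which the phenoxide of 1 displaces chloride from the activated α-chloroketone (SN2, iodide-assisted) while the ester and the aryl methyl ether are inert to K2CO3 in acetone.

Step 2
Reactants: 3 methyl 3-[3-methoxy-4-(2-oxopropoxy)phenyl]propanoate; 4 N,N-dimethylformamide dimethyl acetal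
Product: 6 methyl 3-[3-methoxy-4-[(4-oxo-4H-pyran-3-yl)oxy]phenyl]propanoate, via bis-enaminone 5 (not isolated)
Conditions: Me2NCH(OMe)2 (excess, neat), 110–120 °C, MeOH distilled off; evaporate; then 1 M aq HCl, THF, rt
Reagents that add atoms: N,N-dimethylformamide dimethyl acetal, COC(OC)N(C)C; water, O
Why: Twofold enaminone formation with the amide acetal at the OCH2 and CH3 positions of the ketone should give 5, and aqueous acid hydrolyses one enaminone to the hydroxymethylene ketone whose oxygen adds to the other with loss of dimethylamine, which is the classical cyclodehydration of a 1,3,5-tricarbonyl equivalent to a 4-pyranone; the saturated ester does not react with the amide acetal.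

Step 3
Reactants: 6 methyl 3-[3-methoxy-4-[(4-oxo-4H-pyran-3-yl)oxy]phenyl]propanoate; 7 (4-ethoxy-4-oxobutyl)triphenylphosphonium bromide
Product: 13 ethyl 3-[4-hydroxy-3-[2-methoxy-4-(3-methoxy-3-oxopropyl)phenoxy]phenyl]propanoate, via ylide 8 (not isolated), via pyrylium triflate 9 (not isolated), via pyran adduct 10 (not isolated), via dienal ylide 11 (not isolated), via silyl ether 12 (not isolated)
Conditions: 6, t-BuMe2SiOTf (1.0 equiv), CH2Cl2, 0 °C to rt; cool to −78 °C; add 8 [from 7 (1.1 equiv), KN(SiMe3)2 (1.05 equiv), THF, −78 to 0 °C]; then KN(SiMe3)2 (1.1 equiv), −78 °C to rt; then Bu4NF, AcOH, THF, 0 °C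
Reagents that add atoms: (4-ethoxy-4-oxobutyl)triphenylphosphonium bromide, CCOC(=O)CCC[P+](c1ccccc1)(c1ccccc1)c1ccccc1.[Br-]
Why: Proposed new method: O-silylation of the pyranone carbonyl of 6 should give the 4-silyloxypyrylium triflate 9, whose α-carbon (C6, or equally C2) is attacked by the non-stabilised ylide 8 to give the 2H-pyran 10; 10 should open by 6π-electrocyclic ring opening to a dienal phosphonium salt, which the second equivalent of KN(SiMe3)2 converts into the vinylogous ylide 11. Intramolecular Wittig olefination then closes ring A as a six-membered ring (the ylide carbon adds to the aldehyde carbon, the former C2, and the oxaphosphetane loses Ph3PO carrying the former ring oxygen), giving the aromatic silyl ether 12, which fluoride cleaves to 13. The closest known reaction types are the conversion of 2,4,6-trisubstituted pyrylium salts into benzenes by alkylidenetriphenylphosphoranes and the α-addition of carbon nucleophiles to 4-silyloxypyrylium triflates; their combination on a 3-aryloxy-4-silyloxypyrylium with free α-positions has not been shown. No stereocentre is formed, and the double-bond geometry of the open chain should not matter because 11 is a delocalised phosphonium dienolate that can rotate into the cisoid form needed for closure, with aromatisation as the driving force. No positional selectivity is needed since attack at either α-carbon leads to the same arene; the step needs chemoselectivity for the cationic ring over the two esters, which the far higher electrophilicity of the pyrylium at −78 °C should secure, and exactly one equivalent of t-BuMe2SiOTf so that no silyl triflate remains to silylate the ylide.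

Step 4
Reactants: 13 ethyl 3-[4-hydroxy-3-[2-methoxy-4-(3-methoxy-3-oxopropyl)phenoxy]phenyl]propanoate
Product: 14 3-[3-[4-(2-carboxyethyl)-2-methoxyphenoxy]-4-hydroxyphenyl]propanoic acid
Conditions: LiOH·H2O (6 equiv), THF/MeOH/H2O, rt; then 1 M HCl
Reagents that add atoms: lithium hydroxide, [Li+].[OH-]
Why: Ester saponification (acyl substitution by hydroxide) cleaves the methyl and the ethyl ester alike, while the diaryl ether, the aryl methyl ether and the phenol (as phenoxide) are stable, and acidification returns the diacid.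

Step 5
Reactants: 14 3-[3-[4-(2-carboxyethyl)-2-methoxyphenoxy]-4-hydroxyphenyl]propanoic acid; 15 resorcinol
Product: 16 verbenachalcone, 3-[4-[5-[3-(2,4-dihydroxyphenyl)-3-oxopropyl]-2-hydroxyphenoxy]-3-methoxyphenyl]-1-(2,4-dihydroxyphenyl)propan-1-one
Conditions: resorcinol (6 equiv), BF3·OEt2 (neat), 85–90 °C; then aq NaOAc, EtOAc
Reagents that add atoms: resorcinol, Oc1cccc(O)c1
Why: Friedel–Crafts (Nencki-type) C-acylation of resorcinol by the free acids in BF3·OEt2, in which each boron-activated acid attacks C4 of resorcinol (para to one hydroxyl, ortho to the other, C2 being hindered), the o-hydroxyaryl ketone is held as a BF2 chelate that stops further acylation, and the excess of resorcinol should outrun closure to indanones and acylation of the ring A phenol.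

**Compound list**

1 | methyl 3-(4-hydroxy-3-methoxyphenyl)propanoate | COC(=O)CCc1ccc(O)c(OC)c1 | starting material
2 | chloroacetone (1-chloropropan-2-one) | CC(=O)CCl | starting material
3 | methyl 3-[3-methoxy-4-(2-oxopropoxy)phenyl]propanoate | COC(=O)CCc1ccc(OCC(C)=O)c(OC)c1 | intermediate
4 | N,N-dimethylformamide dimethyl acetal | COC(OC)N(C)C | starting material
5 | methyl 3-[4-[[(1Z,4E)-1,5-bis(dimethylamino)-3-oxopenta-1,4-dien-2-yl]oxy]-3-methoxyphenyl]propanoate (geometry of no consequence) | COC(=O)CCc1ccc(O/C(C(=O)/C=C/N(C)C)=C\N(C)C)c(OC)c1 | intermediate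
6 | methyl 3-[3-methoxy-4-[(4-oxo-4H-pyran-3-yl)oxy]phenyl]propanoate | COC(=O)CCc1ccc(Oc2coccc2=O)c(OC)c1 | intermediate
7 | (4-ethoxy-4-oxobutyl)triphenylphosphonium bromide | CCOC(=O)CCC[P+](c1ccccc1)(c1ccccc1)c1ccccc1.[Br-] | starting material
8 | ethyl 4-(triphenyl-λ5-phosphanylidene)butanoate | CCOC(=O)CCC=P(c1ccccc1)(c1ccccc1)c1ccccc1 | intermediate
9 | 4-[(tert-butyldimethylsilyl)oxy]-3-[2-methoxy-4-(3-methoxy-3-oxopropyl)phenoxy]pyrylium trifluoromethanesulfonate | COC(=O)CCc1ccc(Oc2c[o+]ccc2O[Si](C)(C)C(C)(C)C)c(OC)c1.[O-]S(=O)(=O)C(F)(F)F | intermediate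
10 | [1-[4-[(tert-butyldimethylsilyl)oxy]-5-[2-methoxy-4-(3-methoxy-3-oxopropyl)phenoxy]-2H-pyran-2-yl]-4-ethoxy-4-oxobutyl]triphenylphosphonium trifluoromethanesulfonate (mixture of diastereomers) | CCOC(=O)CCC([P+](c1ccccc1)(c1ccccc1)c1ccccc1)C1OC=C(Oc2ccc(CCC(=O)OC)cc2OC)C(O[Si](C)(C)C(C)(C)C)=C1.[O-]S(=O)(=O)C(F)(F)F | intermediate
11 | ethyl (5Z,7Z)-7-[(tert-butyldimethylsilyl)oxy]-8-[2-methoxy-4-(3-methoxy-3-oxopropyl)phenoxy]-9-oxo-4-(triphenyl-λ5-phosphanylidene)nona-5,7-dienoate (drawn in the form that closes) | CCOC(=O)CCC(=P(c1ccccc1)(c1ccccc1)c1ccccc1)/C=C\C(O[Si](C)(C)C(C)(C)C)=C(/C=O)Oc1ccc(CCC(=O)OC)cc1OC | intermediate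
12 | ethyl 3-[4-[(tert-butyldimethylsilyl)oxy]-3-[2-methoxy-4-(3-methoxy-3-oxopropyl)phenoxy]phenyl]propanoate | CCOC(=O)CCc1ccc(O[Si](C)(C)C(C)(C)C)c(Oc2ccc(CCC(=O)OC)cc2OC)c1 | intermediate
13 | ethyl 3-[4-hydroxy-3-[2-methoxy-4-(3-methoxy-3-oxopropyl)phenoxy]phenyl]propanoate | CCOC(=O)CCc1ccc(O)c(Oc2ccc(CCC(=O)OC)cc2OC)c1 | intermediate
14 | 3-[3-[4-(2-carboxyethyl)-2-methoxyphenoxy]-4-hydroxyphenyl]propanoic acid | OC(=O)CCc1ccc(O)c(Oc2ccc(CCC(=O)O)cc2OC)c1 | intermediate
15 | resorcinol | Oc1cccc(O)c1 | starting material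
16 | verbenachalcone | COc1cc(CCC(=O)c2ccc(O)cc2O)ccc1Oc1cc(CCC(=O)c2ccc(O)cc2O)ccc1O | target

**Step count**

Total steps: 5. Longest linear sequence: 5 steps (1 → 3 → 6 → 13 → 14 → 16).

**Steps most likely to fail**

Step 3 (the new method). The ylide may add at the silyloxy-bearing γ-carbon or attack silicon instead of an α-carbon. The open-chain dienal may be consumed by intermolecular olefination or oligomerisation before it closes. Incomplete pyrylium formation would leave silyl triflate that silylates the ylide. The fallback uses known chemistry: the diaryl ether bond is made by nucleophilic aromatic substitution and the ring A hydroxyl by a Dakin-type oxidation. It sets out from 1 and comes back to the route at 13. The phenoxide of 1 (K2CO3, DMF, 90 °C) should displace fluoride from commercial 4-bromo-2-fluorobenzaldehyde, activated by the ortho formyl group, to give methyl 3-[4-(5-bromo-2-formylphenoxy)-3-methoxyphenyl]propanoate F1. Baeyer–Villiger oxidation with mCPBA in CH2Cl2 should give the aryl formate methyl 3-[4-[5-bromo-2-(formyloxy)phenoxy]-3-methoxyphenyl]propanoate F2, which K2CO3 in MeOH cleaves to the bromophenol methyl 3-[4-(5-bromo-2-hydroxyphenoxy)-3-methoxyphenyl]propanoate F3. A Heck reaction with ethyl acrylate (Pd(OAc)2, P(o-tol)3, Et3N, DMF, 100 °C) should give ethyl (E)-3-[4-hydroxy-3-[2-methoxy-4-(3-methoxy-3-oxopropyl)phenoxy]phenyl]prop-2-enoate F4, and hydrogenation of the cinnamate (H2, Pd/C, EtOAc) gives 13.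

Step 2. The second aminomethylenation, at the methyl group of the mono-enaminone, may stall, and the methyl ester may be partly hydrolysed during the acidic ring closure. The fallback attaches an intact pyranone by copper-mediated O-arylation instead of building it; it sets out from 1 and comes back at 6. Triflation of 1 (Tf2O, pyridine, CH2Cl2, 0 °C) gives methyl 3-[3-methoxy-4-[(trifluoromethanesulfonyl)oxy]phenyl]propanoate F5. Miyaura borylation (bis(pinacolato)diboron, PdCl2(dppf), KOAc, dioxane, 90 °C) gives methyl 3-[3-methoxy-4-(4,4,5,5-tetramethyl-1,3,2-dioxaborolan-2-yl)phenyl]propanoate F6. Chan–Lam coupling of F6 with commercial 3-hydroxy-4H-pyran-4-one (Cu(OAc)2, pyridine, B(OH)3, 4 Å sieves, MeCN, air, 70 °C) should give 6; this aryl partner carries no aldehyde, so the aldol problem does not arise.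

Step 5. Intramolecular acylation to indanones, ester formation and oligomerisation through the ring A phenol, acylation of only one of the two acids, or attack at C2 of resorcinol may erode the twofold acylation. The fallback forms the ketones by aryl-metal addition to amides; it sets out from 14 and comes back at 16. Amide coupling of 14 with MeNH(OMe)·HCl (EDC·HCl, HOBt, N-methylmorpholine, CH2Cl2) gives the bis-Weinreb amide 3-[4-hydroxy-3-[2-methoxy-4-[3-[methoxy(methyl)amino]-3-oxopropyl]phenoxy]phenyl]-N-methoxy-N-methylpropanamide F7. Commercial 4-bromoresorcinol is benzylated (BnBr, K2CO3, DMF) to 2,4-bis(benzyloxy)-1-bromobenzene F8, and bromine–lithium exchange (n-BuLi, THF, −78 °C) gives [2,4-bis(benzyloxy)phenyl]lithium F9. Four equivalents of F9, one being consumed by the phenol, should convert F7 into 1-[2,4-bis(benzyloxy)phenyl]-3-[4-[5-[3-[2,4-bis(benzyloxy)phenyl]-3-oxopropyl]-2-hydroxyphenoxy]-3-methoxyphenyl]propan-1-one F10. Hydrogenolysis of the four benzyl ethers (H2, Pd/C, EtOAc/MeOH) gives 16.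

**Further compounds**

F1 | step 3 | methyl 3-[4-(5-bromo-2-formylphenoxy)-3-methoxyphenyl]propanoate | COC(=O)CCc1ccc(Oc2cc(Br)ccc2C=O)c(OC)c1
F2 | step 3 | methyl 3-[4-[5-bromo-2-(formyloxy)phenoxy]-3-methoxyphenyl]propanoate | COC(=O)CCc1ccc(Oc2cc(Br)ccc2OC=O)c(OC)c1
F3 | step 3 | methyl 3-[4-(5-bromo-2-hydroxyphenoxy)-3-methoxyphenyl]propanoate | COC(=O)CCc1ccc(Oc2cc(Br)ccc2O)c(OC)c1
F4 | step 3 | ethyl (E)-3-[4-hydroxy-3-[2-methoxy-4-(3-methoxy-3-oxopropyl)phenoxy]phenyl]prop-2-enoate | CCOC(=O)/C=C/c1ccc(O)c(Oc2ccc(CCC(=O)OC)cc2OC)c1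
F5 | step 2 | methyl 3-[3-methoxy-4-[(trifluoromethanesulfonyl)oxy]phenyl]propanoate | COC(=O)CCc1ccc(OS(=O)(=O)C(F)(F)F)c(OC)c1
F6 | step 2 | methyl 3-[3-methoxy-4-(4,4,5,5-tetramethyl-1,3,2-dioxaborolan-2-yl)phenyl]propanoate | COC(=O)CCc1ccc(B2OC(C)(C)C(C)(C)O2)c(OC)c1
F7 | step 5 | 3-[4-hydroxy-3-[2-methoxy-4-[3-[methoxy(methyl)amino]-3-oxopropyl]phenoxy]phenyl]-N-methoxy-N-methylpropanamide | CON(C)C(=O)CCc1ccc(O)c(Oc2ccc(CCC(=O)N(C)OC)cc2OC)c1
F8 | step 5 | 2,4-bis(benzyloxy)-1-bromobenzene | Brc1ccc(OCc2ccccc2)cc1OCc1ccccc1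
F9 | step 5 | [2,4-bis(benzyloxy)phenyl]lithium | [Li]c1ccc(OCc2ccccc2)cc1OCc1ccccc1
F10 | step 5 | 1-[2,4-bis(benzyloxy)phenyl]-3-[4-[5-[3-[2,4-bis(benzyloxy)phenyl]-3-oxopropyl]-2-hydroxyphenoxy]-3-methoxyphenyl]propan-1-one | COc1cc(CCC(=O)c2ccc(OCc3ccccc3)cc2OCc2ccccc2)ccc1Oc1cc(CCC(=O)c2ccc(OCc3ccccc3)cc2OCc2ccccc2)ccc1O
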